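**Retrosynthetic overview**

1. The target is released from its 7-O-benzyl ether by hydrogenolysis; the benzyl group keeps O7 distinct from the two hydroxyls involved in ring closure.
2. Ring C is cut at C3–C4 and O1–C2. The feature used is C4, the carbonyl carbon between C4a of ring A and C3, flanked on ring A by the oxygens at C5 and C8a. As a formyl carbon on a ring A with a mirror plane through C4a and C7, it sits between two equivalent hydroxyls, can be metalated next to either, and is joined to C3 of a 2,3-dimethoxybenzoyl sulfoxonium ylide (C3, C2 and ring B).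
3. The aldehyde comes from syringol: O-benzylation, dibromination at the two positions ortho/para to the methoxy groups, Br to OH through the bis(boronate), and formylation of the one free ring carbon.
4. The ylide comes from 2,3-dimethoxybenzoic acid through the acid chloride and dimethylsulfoxonium methylide.
5. Ring order: rings A and B come from the starting materials; ring C is the only ring formed, in the annulation.

Key step: step 8

**Route**

Step 1
Reactants: 1 2,6-dimethoxyphenol (syringol)
Product: 2 2-(benzyloxy)-1,3-dimethoxybenzene
Conditions: BnBr, K2CO3, DMF, 60 °C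
Reagents that add atoms: benzyl bromide, BrCc1ccccc1
Why: Williamson ether synthesis; the phenoxide of syringol should be alkylated cleanly by the reactive benzylic bromide despite its two flanking methoxy groups.

Step 2
Reactants: 2 2-(benzyloxy)-1,3-dimethoxybenzene
Product: 3 3-(benzyloxy)-1,5-dibromo-2,4-dimethoxybenzene
Conditions: NBS (2.1 equiv), MeCN, 0 °C to rt, dark
Reagents that add atoms: N-bromosuccinimide, O=C1CCC(=O)N1Br
Why: Electrophilic aromatic bromination; the two ring positions that are ortho to one methoxy and para to the other are the most activated, the position para to the twisted central benzyloxy group is not, and the benzyl ring and benzylic CH2 should stay untouched under ionic conditions in the dark.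

Step 3
Reactants: 3 3-(benzyloxy)-1,5-dibromo-2,4-dimethoxybenzene
Product: 4 2,2'-[5-(benzyloxy)-4,6-dimethoxy-1,3-phenylene]bis(4,4,5,5-tetramethyl-1,3,2-dioxaborolane)
Conditions: B2pin2 (2.5 equiv), Pd(dppf)Cl2·CH2Cl2 (cat.), KOAc, 1,4-dioxane, 90 °C, N2
Reagents that add atoms: bis(pinacolato)diboron, CC1(C)OB(OC1(C)C)B1OC(C)(C)C(C)(C)O1
Why: Miyaura borylation; zerovalent palladium formed from Pd(dppf)Cl2 inserts into each C–Br bond and acetate-assisted transmetalation with B2pin2 should install both boronates, the aryl ethers being inert.

Step 4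
Reactants: 4 2,2'-[5-(benzyloxy)-4,6-dimethoxy-1,3-phenylene]bis(4,4,5,5-tetramethyl-1,3,2-dioxaborolane)
Product: 5 5-(benzyloxy)-4,6-dimethoxybenzene-1,3-diol
Conditions: 30% aq H2O2, 2 M aq NaOH, THF, 0 °C, N2; then aq Na2S2O3, dilute HCl
Reagents that add atoms: hydrogen peroxide, OO
Why: Oxidation of an aryl boronate by hydroperoxide with 1,2-migration of the aryl group from boron to oxygen places each hydroxyl exactly where boron stood; cold, short, oxygen-free treatment with a reductive quench should protect the electron-rich resorcinol.

Step 5
Reactants: 5 5-(benzyloxy)-4,6-dimethoxybenzene-1,3-diol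
Product: 6 4-(benzyloxy)-2,6-dihydroxy-3,5-dimethoxybenzaldehyde
Conditions: POCl3, DMF, MeCN, 0 °C to rt; then H2O, 50 °C
Reagents that add atoms: N,N-dimethylformamide, CN(C)C=O; water, O
Why: Vilsmeier–Haack formylation; the only unsubstituted ring carbon is ortho to both hydroxyls and para to the benzyloxy group, so the chloroiminium ion should attack there as it does in phloroglucinol-type phenols, and hydrolysis gives the aldehyde.

Step 6
Reactants: 7 2,3-dimethoxybenzoic acid
Product: 8 2,3-dimethoxybenzoyl chloride
Conditions: SOCl2, DMF (cat.), toluene, 70 °C; evaporate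
Reagents that add atoms: thionyl chloride, O=S(Cl)Cl
Why: Standard acyl chloride formation through the chlorosulfite; the aryl methyl ethers are inert.

Step 7
Reactants: 8 2,3-dimethoxybenzoyl chloride; 9 trimethylsulfoxonium iodide
Product: 11 1-(2,3-dimethoxyphenyl)-2-(dimethyl(oxo)-λ6-sulfanylidene)ethan-1-one, via dimethylsulfoxonium methylide 10 (not isolated)
Conditions: 9 (3 equiv), KOtBu (3 equiv), THF, reflux; then 8, 0 °C to rt
Reagents that add atoms: none
Why: The Corey–Chaykovsky methylide is C-acylated by the acid chloride and a second equivalent of methylide deprotonates the acylsulfoxonium salt, which should give the stabilised keto sulfoxonium ylide.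

Step 8
Reactants: 6 4-(benzyloxy)-2,6-dihydroxy-3,5-dimethoxybenzaldehyde; 11 1-(2,3-dimethoxyphenyl)-2-(dimethyl(oxo)-λ6-sulfanylidene)ethan-1-one
Product: 13 7-(benzyloxy)-5-hydroxy-6,8-dimethoxy-2-(2,3-dimethoxyphenyl)-4H-chromen-4-one, via aryl 1,3-diketone 12 (not isolated)
Conditions: [Cp*RhCl2]2 (4 mol %), AgSbF6 (16 mol %), PivOH (2 equiv), 1,2-dichloroethane, 100 °C, N2
Reagents that add atoms: none
Why: Chloride abstraction by AgSbF6 gives a cationic Cp*Rh species (trivalent rhodium) that binds one phenoxide of 6 and cleaves the adjacent formyl C–H bond by carboxylate-assisted metalation to a five-membered acyl rhodacycle; ylide 11 then binds through carbon, loses dimethyl sulfoxide to give a rhodium carbene, migratory insertion of the acyl group forms C3–C4, and protonation by PivOH releases diketone 12 and returns the catalyst. The closest known reaction type is the Cp*Rh-catalysed formyl C–H annulation of salicylaldehydes with aroyl sulfoxonium ylides to flavones, applied here to a 2,6-dihydroxybenzaldehyde. Ring C closes by 6-exo-trig attack of a phenol oxygen of 12 on the ring B ketone (O1–C2), followed by acid-promoted loss of water to the pyranone. No stereocenter is formed. The step needs acyl C–H functionalisation to outrun carbene O–H insertion and decarbonylation, which the phenoxide chelate should secure by holding rhodium at the formyl group; no regiocontrol is needed in the closure because the mirror plane of ring A makes the two hydroxyls equivalent, and the unused one ends as the hydrogen-bonded 5-hydroxyl.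

Step 9
Reactants: 13 7-(benzyloxy)-5-hydroxy-6,8-dimethoxy-2-(2,3-dimethoxyphenyl)-4H-chromen-4-one
Product: 14 5,7-dihydroxy-6,8-dimethoxy-2-(2,3-dimethoxyphenyl)-4H-chromen-4-one (5,7-dihydroxy-6,8,2',3'-tetramethoxyflavone)
Conditions: H2 (1 atm), 10% Pd/C, EtOAc/MeOH, rt
Reagents that add atoms: none
Why: Hydrogenolysis of an aryl benzyl ether over Pd/C; the C2=C3 bond of the flavone is a doubly aryl-conjugated vinylogous ester and is reduced far more slowly, so stopping at one equivalent of hydrogen should give the target with the methyl ethers intact.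

**Compound list**

1 | 2,6-dimethoxyphenol (syringol) | COc1cccc(OC)c1O | starting material
2 | 2-(benzyloxy)-1,3-dimethoxybenzene | COc1cccc(OC)c1OCc1ccccc1 | intermediate
3 | 3-(benzyloxy)-1,5-dibromo-2,4-dimethoxybenzene | COc1c(Br)cc(Br)c(OC)c1OCc1ccccc1 | intermediate
4 | 2,2'-[5-(benzyloxy)-4,6-dimethoxy-1,3-phenylene]bis(4,4,5,5-tetramethyl-1,3,2-dioxaborolane) | COc1c(B2OC(C)(C)C(C)(C)O2)cc(B2OC(C)(C)C(C)(C)O2)c(OC)c1OCc1ccccc1 | intermediate
5 | 5-(benzyloxy)-4,6-dimethoxybenzene-1,3-diol | COc1c(O)cc(O)c(OC)c1OCc1ccccc1 | intermediate
6 | 4-(benzyloxy)-2,6-dihydroxy-3,5-dimethoxybenzaldehyde | O=Cc1c(O)c(OC)c(OCc2ccccc2)c(OC)c1O | intermediate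
7 | 2,3-dimethoxybenzoic acid | COc1cccc(C(=O)O)c1OC | starting material
8 | 2,3-dimethoxybenzoyl chloride | COc1cccc(C(=O)Cl)c1OC | intermediate
9 | trimethylsulfoxonium iodide | C[S+](C)(C)=O.[I-] | starting material
10 | dimethylsulfoxonium methylide | C=S(C)(C)=O | intermediate (not isolated)
11 | 1-(2,3-dimethoxyphenyl)-2-(dimethyl(oxo)-λ6-sulfanylidene)ethan-1-one | COc1cccc(C(=O)C=S(C)(C)=O)c1OC | intermediate
12 | 1-[4-(benzyloxy)-2,6-dihydroxy-3,5-dimethoxyphenyl]-3-(2,3-dimethoxyphenyl)propane-1,3-dione | COc1cccc(C(=O)CC(=O)c2c(O)c(OC)c(OCc3ccccc3)c(OC)c2O)c1OC | intermediate (not isolated)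
13 | 7-(benzyloxy)-5-hydroxy-6,8-dimethoxy-2-(2,3-dimethoxyphenyl)-4H-chromen-4-one | COc1cccc(-c2cc(=O)c3c(O)c(OC)c(OCc4ccccc4)c(OC)c3o2)c1OC | intermediate
14 | 5,7-dihydroxy-6,8-dimethoxy-2-(2,3-dimethoxyphenyl)-4H-chromen-4-one | COc1cccc(-c2cc(=O)c3c(O)c(OC)c(O)c(OC)c3o2)c1OC | target

**Step count**

Total steps: 9. Longest linear sequence: 7 (steps 1, 2, 3, 4, 5, 8, 9); the ylide branch (steps 6, 7) joins at step 8.

**Steps most likely to fail**

Step 8. The carbene may insert into one of the free phenolic O–H bonds, the acyl rhodium may lose CO, or the 5-hydroxy-4-keto chelate of the product may tie up the catalyst so that turnover stops. The fallback sets out from resorcinol 5 and acid chloride 8 and builds the same diketone without a metal catalyst. Hoesch acylation of 5 with acetonitrile (ZnCl2, HCl gas, Et2O, 0 °C) should give 1-[4-(benzyloxy)-2,6-dihydroxy-3,5-dimethoxyphenyl]ethan-1-iminium chloride F1. Warming F1 in water should hydrolyse it to 1-[4-(benzyloxy)-2,6-dihydroxy-3,5-dimethoxyphenyl]ethan-1-one F2. Treating F2 with LiHMDS (4 equiv, THF, −78 °C) and then 8 should C-aroylate the lithium enolate (Baker–Venkataraman-type diketone formation) and comes back to the route at diketone 12. TsOH in toluene at 80 °C then cyclodehydrates 12 to 13.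

Step 3. The second oxidative addition on the electron-rich, ortho-substituted ring may be slow, so that mono-borylation and protodebromination compete and a mixture results. The fallback sets out from dibromide 3 and replaces both bromides by hydroxyl directly in a copper-catalysed C–O coupling (Cu(acac)2, N,N'-bis(4-hydroxy-2,6-dimethylphenyl)oxalamide, LiOH·H2O, DMSO/H2O, 90 °C, N2). It comes back at resorcinol 5 and bypasses 4 and step 4 (no new compound, F0).

Step 5. The chloroiminium ion may react at the phenol oxygens instead of the crowded carbon between them, or the acidic hydrolysis may start to cleave the benzyl ether. The fallback sets out from resorcinol 5 and uses the magnesium-mediated ortho-formylation (Casnati–Skattebøl: MgCl2, Et3N, paraformaldehyde, MeCN, reflux). There the magnesium phenoxide delivers formaldehyde to the ortho carbon and a hydride shift to a second formaldehyde gives the aldehyde under basic conditions. It comes back at aldehyde 6 (no new compound, F0).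

**Further compounds**

F1 | step 8 | 1-[4-(benzyloxy)-2,6-dihydroxy-3,5-dimethoxyphenyl]ethan-1-iminium chloride | CC(=[NH2+])c1c(O)c(OC)c(OCc2ccccc2)c(OC)c1O.[Cl-]
F2 | step 8 | 1-[4-(benzyloxy)-2,6-dihydroxy-3,5-dimethoxyphenyl]ethan-1-one | CC(=O)c1c(O)c(OC)c(OCc2ccccc2)c(OC)c1O
F0 | step 3 | none | none
F0 | step 5 | none | none
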